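**Retrosynthetic overview**
- Last bond: the C3–O ester bond, formed with inversion (Mitsunobu) between the 3α-alcohol of eremophila-1,7(11),9-trien-8-one and (2E,4E,6S)-6-methylocta-2,4-dienoic acid. The acid comes from (S)-2-methylbutan-1-ol by oxidation and a vinylogous Horner–Wadsworth–Emmons reaction.
- The oxidised decalin is simplified by removing in turn the C3 hydroxyl (allylic hydroxylation), the C1=C2 alkene (dienol dehydrogenation), the conjugation of the C7=C11 alkene (isopropenyl shift) and the C8 carbonyl (allylic oxidation). This leads back to (+)-aristolochene.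
- Feature on which the strategy rests: ring A (C1–C5, C10) and ring B (C5–C10), with the cis C4 secondary methyl, the C5 quaternary methyl, the C9=C10 alkene and the three-carbon unit on C7, are the aristolochene skeleton with the target's absolute configuration at C4 and C5.
- Aristolochene is disconnected at C6–C7 and C5–C10 to acyclic (2E,6E)-farnesyl diphosphate (two steps from farnesol). The cyclase first closes the ten-membered germacrene ring (C6–C7), then divides it transannularly (C5–C10) into rings A and B in one event, with the methyl shift from C10 to C5.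

Key step: step 3

Assumption: eremophilane numbering is used throughout, β denotes the decalin face that carries the C4 and C5 methyl groups, and the recombinant cyclase is treated as a catalyst obtained by standard heterologous expression, not as a starting material.

**Route**

Step 1
Reactants: 1 (2E,6E)-farnesol
Product: 2 (2E,6E)-farnesyl chloride
Conditions: NCS, Me2S, CH2Cl2, −40 → 0 °C
Reagents that add atoms: N-chlorosuccinimide, O=C1CCC(=O)N1Cl
Why: Corey–Kim-type chlorination of a primary allylic alcohol: the alkoxysulfonium ion formed from 1 is displaced by chloride at C1 in an SN2 step, so the chloride should form without allylic transposition and with both E alkenes intact.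

Step 2
Reactants: 2 (2E,6E)-farnesyl chloride
Product: 4 (2E,6E)-farnesyl diphosphate trisammonium salt, via farnesyl diphosphate bis(tetrabutylammonium) salt 3 (not isolated)
Conditions: (n-Bu4N)3HP2O7, MeCN, rt; then Dowex 50W (NH4+ form), aq. NH4HCO3/i-PrOH; lyophilise; cellulose chromatography
Reagents that add atoms: tris(tetrabutylammonium) hydrogen diphosphate, CCCC[N+](CCCC)(CCCC)CCCC.CCCC[N+](CCCC)(CCCC)CCCC.CCCC[N+](CCCC)(CCCC)CCCC.OP(=O)([O-])OP(=O)([O-])[O-]; ammonium hydrogencarbonate, [NH4+].OC([O-])=O
Why: SN2 displacement of the primary allylic chloride by the lipophilic diphosphate salt in a dipolar aprotic solvent (the standard pyrophosphorylation of allylic halides), followed by cation exchange to the water-soluble ammonium salt that the enzyme accepts.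

Step 3
Reactants: 4 (2E,6E)-farnesyl diphosphate trisammonium salt
Product: 6 (+)-aristolochene, via (S)-germacrene A 5 (not isolated)
Conditions: recombinant aristolochene synthase (Aspergillus terreus enzyme expressed in E. coli), MgCl2, Tris·HCl buffer pH 7.5, 2-mercaptoethanol, glycerol, pentane overlay, 25 °C
Reagents that add atoms: none
Why: Magnesium-assisted ionisation of the diphosphate gives the C6 allylic cation, which is captured by C7 of the distal C7=C11 alkene to close the ten-membered ring (C6–C7 bond) and, after loss of a C12 proton, gives enzyme-bound (S)-germacrene A 5; reprotonation of its C1=C10 alkene at C1 then triggers transannular attack of the C4=C5 alkene through C5 (C5–C10 bond), which divides the macrocycle into rings A and B as the trans-fused eudesmyl cation, and a 1,2-hydride shift (C5 to C4), a 1,2-methyl shift (C10 to C5) and loss of a C9 proton deliver the C9=C10 alkene. The reaction type is a terpene-cyclase cation–olefin cascade with Wagner–Meerwein shifts, the known conversion of farnesyl diphosphate into (+)-aristolochene by aristolochene synthase. The macrocyclisation is a 1,10-closure in which the attacking alkene stays exocyclic, and the transannular closure is 6-endo for ring A and 6-exo for ring B. C7 is set by the face of the C7=C11 alkene that the folded chain presents to C6 in the active site; C4 and C5 are set because the hydrogen on C5 and the methyl on C10 are antiperiplanar in the eudesmyl cation and migrate suprafacially on opposite faces, which leaves the two methyl groups cis. The step needs 1,10- over 1,6- or 1,11-cyclisation, no quenching by water at the germacrene or eudesmyl stage, and regioselective loss of the C9 proton; the (2E,6E) geometry of 4 and the hydrophobic active-site contour, which fixes the chain fold and shields the cations, secure them.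

Step 4
Reactants: 6 (+)-aristolochene
Product: 7 (4S,5R,7S)-eremophila-9,11-dien-8-one
Conditions: t-BuOOH (70% in H2O), Rh2(cap)4 (cat.; cap = caprolactamate), K2CO3, CH2Cl2, rt
Reagents that add atoms: tert-butyl hydroperoxide, CC(C)(C)OO
Why: Allylic C–H oxidation by a Rh2(cap)4-initiated tert-butylperoxyl radical chain: hydrogen is abstracted at C8, the methylene attached to the vinylic CH of the trisubstituted C9=C10 alkene (the site preference seen in the valencene-to-nootkatone and Δ5-steroid-to-7-ketone oxidations), and the oxygenated carbon collapses to the conjugated C8 ketone; no stereocentre is formed, C4 and C5 are untouched, and the configuration at C7 no longer matters because step 5 removes it.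

Step 5
Reactants: 7 (4S,5R,7S)-eremophila-9,11-dien-8-one
Product: 8 (4S,5R)-eremophila-7(11),9-dien-8-one (the dehydrofukinone structure)
Conditions: NaOMe (cat.), MeOH, 0 °C → rt
Reagents that add atoms: none
Why: Base-catalysed prototropic alkene isomerisation through the cross-conjugated dienolate (deprotonation at C7, reprotonation at C12) moves the isopropenyl alkene into conjugation with the C8 carbonyl as the thermodynamically favoured tetrasubstituted C7=C11 alkene and erases the C7 stereocentre.

Step 6
Reactants: 8 (4S,5R)-eremophila-7(11),9-dien-8-one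
Product: 10 (4S,5R)-eremophila-1,7(11),9-trien-8-one, via linear dienol 9 (not isolated)
Conditions: chloranil, t-BuOH, reflux
Reagents that add atoms: none
Why: Quinone dehydrogenation of an enone to the linear dienone (the chloranil method that turns Δ4-3-keto steroids into Δ4,6-dienones): with C7 blocked, enolisation toward C1 gives the linear dienol 9 (ring-internal and more substituted than the alternative toward an isopropylidene methyl), chloranil abstracts hydride from C2 to an oxygen-stabilised cation, and proton loss gives the C1=C2 alkene in conjugation with C9=C10 and C8=O; C4 and C5 are not involved.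

Step 7
Reactants: 10 (4S,5R)-eremophila-1,7(11),9-trien-8-one
Product: 11 (3R,4R,5R)-3-hydroxyeremophila-1,7(11),9-trien-8-one (3α-alcohol)
Conditions: SeO2 (0.5 equiv), t-BuOOH (in decane), CH2Cl2, rt → 40 °C
Reagents that add atoms: tert-butyl hydroperoxide, CC(C)(C)OO; selenium dioxide, O=[Se]=O
Why: Selenium dioxide allylic hydroxylation (Riley-type, catalytic in SeO2 with tert-butyl hydroperoxide as terminal oxidant): ene reaction of the C1=C2 alkene (Se to C1, hydrogen from C3, the only allylic C–H this alkene has) and [2,3]-sigmatropic shift return the alkene to C1=C2 and place oxygen on C3, the whole sequence being suprafacial on the α-face opposite the C4 and C5 methyl groups, so that the new C3 stereocentre should be 3α (3R); the ketone has no α-hydrogen, and the tetrasubstituted C7=C11 alkene is deactivated by direct conjugation and would need a Se–C bond at the hindered C7.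

Step 8
Reactants: 12 (S)-2-methylbutan-1-ol
Product: 13 (S)-2-methylbutanal
Conditions: TEMPO (cat.), KBr (cat.), NaOCl, NaHCO3, CH2Cl2/H2O, 0 °C
Reagents that add atoms: none
Why: TEMPO-catalysed hypochlorite oxidation (Anelli oxidation) at 0 °C and pH near 9 stops at the aldehyde and should leave the α-stereocentre of 2-methylbutanal intact; the volatile aldehyde is used at once.

Step 9
Reactants: 13 (S)-2-methylbutanal; 14 triethyl 4-phosphonocrotonate
Product: 16 ethyl (2E,4E,6S)-6-methylocta-2,4-dienoate, via lithiated phosphonate 15 (not isolated)
Conditions: 14, LiN(SiMe3)2 (slight deficit), THF, −78 °C; then 13, −78 → 0 °C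
Reagents that add atoms: none
Why: Vinylogous Horner–Wadsworth–Emmons olefination: the α-phosphonyl carbanion 15 adds to the aldehyde and elimination of diethyl phosphate gives the new C4=C5 alkene E-selectively while the C2=C3 alkene stays E; adding the aldehyde at −78 °C to an anion solution free of excess amide base protects the α-stereocentre (C6 of the product), which the bond-forming events do not touch.

Step 10
Reactants: 16 ethyl (2E,4E,6S)-6-methylocta-2,4-dienoate
Product: 17 (2E,4E,6S)-6-methylocta-2,4-dienoic acid
Conditions: LiOH, THF/MeOH/H2O, rt; then 1 M HCl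
Reagents that add atoms: lithium hydroxide, [Li+].[OH-]
Why: Saponification (acyl–oxygen ester hydrolysis) with aqueous LiOH at room temperature; hydroxide is too weak a base to deprotonate the ε-C–H at C6, so the stereocentre and both E alkenes should survive.

Step 11
Reactants: 11 (3R,4R,5R)-3-hydroxyeremophila-1,7(11),9-trien-8-one; 17 (2E,4E,6S)-6-methylocta-2,4-dienoic acid
Product: 18 (3S,4R,5R)-8-oxoeremophila-1,7(11),9-trien-3-yl (2E,4E,6S)-6-methylocta-2,4-dienoate (CNP0215744.1)
Conditions: PPh3, DIAD, toluene, 0 °C → rt
Reagents that add atoms: none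
Why: Mitsunobu esterification: PPh3 and DIAD turn the C3 hydroxyl of 11 into an oxyphosphonium leaving group that the carboxylate of 17 displaces by SN2 with inversion, converting the 3α (3R) alcohol into the 3β (3S) ester cis to the C4 and C5 methyl groups as required; the cation that an SN1 path would need is destabilised by the dienone.

**Compound list**

1 | (2E,6E)-farnesol | CC(C)=CCC/C(C)=C/CC/C(C)=C/CO | starting material
2 | (2E,6E)-farnesyl chloride | CC(C)=CCC/C(C)=C/CC/C(C)=C/CCl | intermediate
3 | bis(tetrabutylammonium) hydrogen (2E,6E)-farnesyl diphosphate | CC(C)=CCC/C(C)=C/CC/C(C)=C/COP(=O)([O-])OP(=O)(O)[O-].CCCC[N+](CCCC)(CCCC)CCCC.CCCC[N+](CCCC)(CCCC)CCCC | intermediate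
4 | (2E,6E)-farnesyl diphosphate, trisammonium salt | CC(C)=CCC/C(C)=C/CC/C(C)=C/COP(=O)([O-])OP(=O)([O-])[O-].[NH4+].[NH4+].[NH4+] | intermediate
5 | (S)-germacrene A, (1(10)E,4E,7S)-germacra-1(10),4,11-triene, enzyme-bound | C/C1=C\CC/C(C)=C/C[C@@H](C(C)=C)CC1 | intermediate
6 | (+)-aristolochene, (4S,5R,7S)-eremophila-9,11-diene | C1CCC2=CC[C@H](C(C)=C)C[C@]2(C)[C@H]1C | intermediate
7 | (4S,5R,7S)-eremophila-9,11-dien-8-one | C1CCC2=CC(=O)[C@H](C(C)=C)C[C@]2(C)[C@H]1C | intermediate
8 | (4S,5R)-eremophila-7(11),9-dien-8-one (the dehydrofukinone structure) | C1CCC2=CC(=O)C(=C(C)C)C[C@]2(C)[C@H]1C | intermediate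
9 | (4S,5R)-eremophila-1(10),7(11),8-trien-8-ol (linear dienol) | C1CC=C2C=C(O)C(=C(C)C)C[C@]2(C)[C@H]1C | intermediate
10 | (4S,5R)-eremophila-1,7(11),9-trien-8-one | C1C=CC2=CC(=O)C(=C(C)C)C[C@]2(C)[C@H]1C | intermediate
11 | (3R,4R,5R)-3-hydroxyeremophila-1,7(11),9-trien-8-one (3α-alcohol, hydroxyl on the face opposite both methyl groups) | O[C@@H]1C=CC2=CC(=O)C(=C(C)C)C[C@]2(C)[C@H]1C | intermediate
12 | (S)-2-methylbutan-1-ol | CC[C@H](C)CO | starting material
13 | (S)-2-methylbutanal | CC[C@H](C)C=O | intermediate
14 | triethyl 4-phosphonocrotonate | CCOC(=O)/C=C/CP(=O)(OCC)OCC | starting material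
15 | lithium salt of the α-phosphonyl carbanion of 14 | CCOC(=O)/C=C/[CH-]P(=O)(OCC)OCC.[Li+] | intermediate
16 | ethyl (2E,4E,6S)-6-methylocta-2,4-dienoate | CC[C@H](C)/C=C/C=C/C(=O)OCC | intermediate
17 | (2E,4E,6S)-6-methylocta-2,4-dienoic acid | CC[C@H](C)/C=C/C=C/C(=O)O | intermediate
18 | (3S,4R,5R)-8-oxoeremophila-1,7(11),9-trien-3-yl (2E,4E,6S)-6-methylocta-2,4-dienoate, also named (1R,2S,8aR)-1,8a-dimethyl-6-oxo-7-(propan-2-ylidene)-1,2,6,7,8,8a-hexahydronaphthalen-2-yl (2E,4E,6S)-6-methylocta-2,4-dienoate | CC[C@H](C)/C=C/C=C/C(=O)O[C@H]1C=CC2=CC(=O)C(=C(C)C)C[C@]2(C)[C@H]1C | target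

**Step count and risks**

Total steps: 11. Longest linear sequence: 8 steps (steps 1–7 and 11, from farnesol 1).

Steps most likely to fail:

1. Step 7. The selenium oxidant may engage the isopropylidene methyl groups or C6 instead of C3, over-oxidise the new allylic alcohol to the C3 ketone, or deliver oxygen with poor facial selectivity. The fallback sets out from 10 and comes back to the route at 18. Wohl–Ziegler bromination (NBS, AIBN cat., PhCF3, 80 °C) abstracts the C3 hydrogen to the most delocalised radical, and bromine transfer to its open α-face should give (3R,4R,5R)-3-bromoeremophila-1,7(11),9-trien-8-one F1. Acid 17 is converted with Cs2CO3 in DMF into caesium (2E,4E,6S)-6-methylocta-2,4-dienoate F2, which displaces the allylic bromide by SN2 with inversion at 0 °C → rt. This gives 18 directly and bypasses steps 7 and 11.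

2. Step 11. The SN2 displacement at C3 has to come from the β-face past the C4 and C5 methyl groups, so the activated alcohol may instead eliminate toward C4 to the extended tetraenone, react by SN2′ at C1, or be acylated with retention. The fallback sets out from 11 and comes back at 18. Dess–Martin periodinane (NaHCO3, CH2Cl2, 0 °C) oxidises 11 to (4R,5R)-eremophila-1,7(11),9-triene-3,8-dione F3, which is used at once to avoid enolisation at C4. Luche reduction (NaBH4, CeCl3·7H2O, MeOH, −78 °C) should attack the less hindered and more electrophilic C3 carbonyl from the α-face and give (3S,4R,5R)-3-hydroxyeremophila-1,7(11),9-trien-8-one F4, the 3β-alcohol. Steglich acylation with 17 (EDC·HCl, DMAP, CH2Cl2) then gives 18 with retention. This sequence also accepts a mixture of C3 epimers from step 7.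

3. Step 4. Hydrogen abstraction may be unselective (C1 instead of C8, or the tertiary allylic C7–H), the isopropenyl group may be oxidised, and the enone formed may be oxidised further at C1. The fallback sets out from 6 and comes back at 7, and fixes the regiochemistry by ionic steps. mCPBA (NaHCO3, CH2Cl2, −20 °C) epoxidises the trisubstituted C9=C10 alkene in preference to the 1,1-disubstituted isopropenyl group, from the face opposite the C5 methyl, to give 9α,10α-epoxyeremophil-11-ene F5. PhSeNa (from PhSeSePh and NaBH4, EtOH, reflux) opens the epoxide at the secondary C9 in a trans-diaxial manner to 9β-(phenylselanyl)eremophil-11-en-10α-ol F6. H2O2 (THF, 0 °C → rt) gives the selenoxide of this hydroxy selenide F7, whose syn-elimination can only use a C8 hydrogen and yields the tertiary allylic alcohol eremophila-8,11-dien-10α-ol F8. Babler–Dauben oxidative transposition with pyridinium chlorochromate, [C5H5NH][CrO3Cl], in CH2Cl2 moves the oxygen to C8 and gives 7.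

Further compounds
F1 | step 7 | (3R,4R,5R)-3-bromoeremophila-1,7(11),9-trien-8-one | Br[C@@H]1C=CC2=CC(=O)C(=C(C)C)C[C@]2(C)[C@H]1C
F2 | step 7 | caesium (2E,4E,6S)-6-methylocta-2,4-dienoate | CC[C@H](C)/C=C/C=C/C(=O)[O-].[Cs+]
F3 | step 11 | (4R,5R)-eremophila-1,7(11),9-triene-3,8-dione | O=C1C=CC2=CC(=O)C(=C(C)C)C[C@]2(C)[C@H]1C
F4 | step 11 | (3S,4R,5R)-3-hydroxyeremophila-1,7(11),9-trien-8-one (3β-alcohol) | O[C@H]1C=CC2=CC(=O)C(=C(C)C)C[C@]2(C)[C@H]1C
F5 | step 4 | 9α,10α-epoxyeremophil-11-ene (aristolochene 9,10-epoxide, oxygen on the face opposite the C5 methyl) | C1CC[C@@]23O[C@@H]2C[C@H](C(C)=C)C[C@]3(C)[C@H]1C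
F6 | step 4 | 9β-(phenylselanyl)eremophil-11-en-10α-ol | C1CC[C@@]2(O)[C@@H]([Se]c3ccccc3)C[C@H](C(C)=C)C[C@]2(C)[C@H]1C
F7 | step 4 | 9β-(phenylseleninyl)eremophil-11-en-10α-ol (selenoxide, not isolated) | C1CC[C@@]2(O)[C@@H]([Se](=O)c3ccccc3)C[C@H](C(C)=C)C[C@]2(C)[C@H]1C
F8 | step 4 | eremophila-8,11-dien-10α-ol | C1CC[C@@]2(O)C=C[C@H](C(C)=C)C[C@]2(C)[C@H]1C
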